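The constants of this chemistry are not given to me, so I read from the runs the one constant that counts time in the flask, and I first ask which charges it depends on.

| setting | ochre | violet | amber | flask |
|---|---|---|---|---|
| substrate | 0.35 M | 0.35 M | 0.17 M | 0.35 M |
| first nucleophile | 0.44 M | 0.69 M | 0.315 M | 0.315 M |
| gas | 40 mM (held) | 40 mM (held) | 40 mM (held) | 40 mM (held) |
| remark | run made earlier | run made earlier | run made earlier |  |
| time |  |  |  | 20 min |

- ochre (time / min: other capture product / %, target / %): 1.50: 8.3, 1.0; 2.50: 13.4, 1.4; 4.00: 20.9, 1.2; 6.00: 29.7, 0.9; 8.00: 39.0, 1.1; 12.0: 51.8, 0.9; 20.0: 69.7, 1.2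
- violet (time / min: other capture product / %, target / %): 1.50: 7.0, 2.3; 2.50: 13.5, 3.4; 4.00: 21.3, 2.2; 6.00: 29.6, 1.4; 8.00: 37.5, 2.1; 12.0: 51.9, 2.0; 20.0: 71.3, 0.2
- amber (time / min: other capture product / %, target / %): 1.50: 8.5, 1.1; 3.00: 15.9, 1.3; 6.00: 31.4, 0.4; 10.0: 46.9, 0.2; 20.0: 71.3, 0

(standard deviation of a reading: 0.5 percentage points)

- share of other capture product in other capture product plus target at 12 s
- share of other capture product in other capture product plus target at 2.0 min
- share of other capture product in other capture product plus target at 20 min
- which of other capture product and target there is more of at 20 min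

- the numbers in the tables scatter with a standard deviation of 0.5 percentage points
- at the start none of the gas is in solution

I take the charges in turn and judge each by the sum of both products at 20.0 min. Going from [substrate] = 0.35 M in ochre to 0.17 M in amber, with [first nucleophile] changing as well, moves the sum from 70.9% to 71.3%, against a scatter of 0.5 percentage points, so the substrate charge need not be known well. Going from [first nucleophile] = 0.44 M in ochre to 0.69 M in violet moves the sum by 0.6 points, but target at 2.50 min goes from 1.4% to 3.4%. This charge therefore matters for the split, and since the flask's 0.315 M equals amber's 0.315 M, I read target from amber. The gas stands at 40 mM in the flask as in amber, so that number carries over untested.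

Elapsed time is what must be known well. The sum looks like first-order loss of substrate, and amber gives 11.1 min. I carry this as the conversion half-life, the time in which the substrate not yet in the two products falls to half. At 2.0 min the flask has run 0.180 half-lives, so the sum is 11.7%. Amber's target there lies near 1.20%, so I expect a share of 89.7%. At 20 min, with amber's target at 0.2% and then 0%, I expect about 99.7%. At 12 s, 0.0180 half-lives give a sum of 1.24%, too close to the scatter and too far before the first reading for me to commit to a share.

The forecast gives 50%, 91%, 99% and other capture product ahead, its early figure being “roughly half”.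

The flask gives 44.2%, 90.0% and 99.5%, with other capture product ahead at 71.0% against 0.373% target.

    second nucleophile + intermediate → other capture product (k = 100 M⁻¹ min⁻¹)
    substrate ⇌ intermediate (K = 0.0270, k = 0.170 min⁻¹)
    first nucleophile + intermediate ⇌ target (K = 2.60 M⁻¹, k = 19.0 M⁻¹ min⁻¹)
    intermediate → side product (k = 0.0560 min⁻¹)
    gas ⇌ second nucleophile, rate k5*(csat - [second nucleophile]) (kL = 12.0 min⁻¹)

Target in the flask stands at its highest, 1.24%, at 1.11 min. The half-life puts the sum at 10.0 min at 46.4%, and the flask then holds 46.0% other capture product and 0.712% target. In the neighbour flask with 0.079 M of first nucleophile, the same 1.80 half-lives put the sum at 71.3%, and that flask holds 71.3% other capture product and 0.0930% target.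

(The earlier runs and the new flask stem from a simulated flask with made-up constants, noise included.)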